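**Remark (assumption):** The SMILES is read as the (2S,4R,6S) isomer, in which the aryl group on C2, the hydroxyl on C4 and the arylethyl chain on C6 are all cis (all equatorial). Compounds 1, 2 and 7 are taken as commercial. The ring numbering of the target (O1, aryl-bearing C2, carbinol C4, chain-bearing C6) is used for all intermediates.

## Structural features

The target is a cyclised diarylheptanoid: an oxane ring O1–C2–C3–C4–C5–C6 with a 3,4-dihydroxy-5-methoxyphenyl group directly on C2, a hydroxyl on C4 and a 2-(4-hydroxyphenyl)ethyl chain on C6. The stereocentres C2 (S), C4 (R) and C6 (S) are not adjacent; they stand in a 1,3,5-relationship around the ring, and all three substituents are equatorial in the chair. C2 is both benzylic to a very electron-rich arene (para to a phenolic oxygen) and bound to O1, so the C2–O1 bond is open to acid ionisation and to hydrogenolysis. The free catechol is oxidation-sensitive and must stay masked to the end. The real difficulty is to set C2 against C6 across the ring oxygen in one absolute sense without letting the stabilised C2 cation scramble; C4 is easy once a 2,6-diequatorial oxan-4-one exists. The key step exploits this: if O1–C2 is kept and C2–C3 is cut, C2 becomes the CH2 of an ordinary electron-rich benzyl ether, the most easily oxidised C–H position of an acyclic precursor. In one sentence: hydride is abstracted oxidatively from the benzylic ether CH2 of the acyclic enol acetate 12, and the resulting oxocarbenium ion is captured by the enol acetate to close the oxan-4-one 14.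

## Logic of the disconnections

**16 from 15.** No skeletal bond is cut. The three phenolic O–H bonds are traced back to O–C bonds: one O–CH2Ph and the two C–O bonds of a CPh2 ketal on the catechol. The gain is a substrate whose phenols are inert to oxidant, Grignard reagent, acetylide and hydride. The demand is one hydrogenolysis that cleaves these O–C bonds and spares the benzylic C2–O1 bond.

**15 from 14.** The C4–H bond is cut, so the carbinol goes back to a ketone. This removes one stereocentre and leaves a 2,6-cis-oxan-4-one. The demand is axial hydride delivery to the diequatorial chair, so that the C4 hydroxyl ends up equatorial.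

**14 from 12 (through 13).** The ring bond C2–C3 is cut and a hydrogen is put back on C2; the C4 carbonyl returns to an enol acetate. This is the strategic cut: ring and C2 stereocentre vanish together, and the precursor is an acyclic benzyl ether with the single stereocentre C6. The forward step must abstract hydride only at the ArCH2–O carbon, pass through an E-configured cation in a chair, and leave C6 untouched.

**12 from 11.** The C4–OAc bond and one C3–H bond are cut, which returns the enol acetate to a terminal alkyne. The gain is a robust masked enol that survives the ether formation. The demand is Markovnikov addition of acetic acid across the alkyne.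

**11 from 6 and 10.** The ether bond between the oxygen on C6 and the benzylic carbon (the later O1–C2 bond) is cut. This splits the molecule into its two aryl halves and makes the route convergent. The demand is alkylation of a secondary alcohol without touching its C–O bond, the ketal or the alkyne.

**10 from 9, 9 from 8, 8 from 7.** These are functional-group steps on the aryl half: the imidate C–O bond, the benzylic C–H bond from the aldehyde, and the two ketal C–O bonds. The gain is a commercial trioxygenated benzaldehyde. The demand is a catechol mask that has no oxidisable C–H and falls off in the final hydrogenolysis.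

**6 from 4 (through 5).** The C–C bond between the future C5 methylene and the future C4 alkyne carbon is cut. The gain is a two-carbon nucleophile plus a chlorohydrin that becomes a terminal epoxide in the flask. The demand is attack only at the terminal epoxide carbon, so that the stereocentre is never a reaction site.

**4 from 1 and 2 (through 3).** The C–C bond between the two methylenes of the arylethyl chain is cut. This leads to a benzylic halide and a three-carbon epoxide that carries the only purchased stereocentre, the later C6. The demand is copper-catalysed attack at the epoxide CH2 in preference to the chloromethyl group.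

## Other disconnections considered

**Alternative 1:** Prins cyclisation, the route that comes to mind first. The cut is O1–C2 plus C2–C3, with the C4 oxygen delivered by the acid. Homoallylic alcohol A1 and aldehyde 8 would condense in trifluoroacetic acid to the all-cis trifluoroacetate A2, and methanolysis would give 15. It is shorter on paper, but it is the obvious route and fails the first test. There is also a mechanistic ground. With this very electron-rich aldehyde the oxocarbenium ion is strongly stabilised and long-lived in protic acid. That opens the 2-oxonia-Cope and allyl-transfer manifold, which would be expected to cause side-chain exchange and erosion of enantiopurity, and the strong acid threatens the CPh2 ketal. The chosen plan forms the same type of cation under buffered, anhydrous conditions and traps it with a much more nucleophilic enol acetate.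

**Alternative 2:** Catalytic asymmetric hetero-Diels–Alder reaction. The cut is O1–C2 plus C5–C6. Silyloxydiene A3 (two steps from 8) and aldehyde A4 would combine under a chiral Cr(III) Schiff-base catalyst to the cis cycloadduct A5, and desilylation would give 14. Here the absolute sense and the C2/C6 relationship both rest on catalyst control. The partners are poorly matched: a donor-aryl-terminated monosilyloxy diene and an unactivated, enolisable aliphatic aldehyde. The route is no shorter than the chosen one, which buys C6 and relays it to C2 through a chair.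

**Alternative 3:** C-Aryl addition to a lactone followed by ionic reduction. The cut is the C2–aryl bond and the C2–H bond. The aryllithium from bromide A7 would add to lactone A6 to give hemiketal A8. Reduction with Et3SiH and BF3·OEt2, by axial hydride delivery to the cyclic oxocarbenium ion, then desilylation, would lead to 15. The lactone A6 must already carry C4 and C6, which means a separate anti-1,3-diol synthesis of several steps. The Lewis-acid step also places a cation β to the C4 silyloxy group (risk of elimination) and next to the acid-labile ketal. The chosen plan creates C2 and C4 from C6 alone and is shorter.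

Key step: step 8

## Steps

Step 1
Reactants: 1 1-(benzyloxy)-4-(chloromethyl)benzene; 2 (S)-epichlorohydrin
Product: 4 (2S)-4-[4-(benzyloxy)phenyl]-1-chlorobutan-2-ol, via [4-(benzyloxy)benzyl]magnesium chloride 3 (not isolated)
Conditions: Mg, THF, 0 °C to rt (slow addition of 1); then 2, CuI (10 mol %), THF, −40 to −20 °C
Reagents that add atoms: none
Why: Benzylic Grignard formation, then copper-catalysed SN2 opening of the epoxide at its unsubstituted CH2 (Cu-catalysed Grignard epoxide opening); the C–O bond at the stereocentre of 2 is not touched, so 4 should keep the (S) configuration, and the primary chloride survives at low temperature.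

Step 2
Reactants: 4 (2S)-4-[4-(benzyloxy)phenyl]-1-chlorobutan-2-ol
Product: 6 (3S)-1-[4-(benzyloxy)phenyl]hex-5-yn-3-ol, via (2S)-2-{2-[4-(benzyloxy)phenyl]ethyl}oxirane 5 (not isolated)
Conditions: HC≡CLi·H2NCH2CH2NH2 (3.5 equiv), DMSO, 0 °C to rt
Reagents that add atoms: lithium acetylide ethylenediamine complex, [Li+].[C-]#C.NCCN
Why: The first equivalent of acetylide deprotonates the alcohol and the alkoxide closes epoxide 5 by intramolecular Williamson displacement of chloride; a second equivalent opens 5 at the terminal carbon (SN2 epoxide opening by an acetylide), so the carbinol carbon is never a reaction site and should stay (S).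

Step 3
Reactants: 7 3,4-dihydroxy-5-methoxybenzaldehyde
Product: 8 7-methoxy-2,2-diphenyl-1,3-benzodioxole-5-carbaldehyde
Conditions: Ph2CCl2, K2CO3, MeCN, rt to 60 °C
Reagents that add atoms: dichlorodiphenylmethane, ClC(Cl)(c1ccccc1)c1ccccc1
Why: Double O-alkylation of the catechol by the gem-dichloride gives the cyclic diphenylmethylene ketal (benzodioxole formation); the ketal has no C–H bond that the later oxidant could attack and is removable by hydrogenolysis.

Step 4
Reactants: 8 7-methoxy-2,2-diphenyl-1,3-benzodioxole-5-carbaldehyde
Product: 9 (7-methoxy-2,2-diphenyl-1,3-benzodioxol-5-yl)methanol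
Conditions: NaBH4, MeOH/THF, 0 °C
Reagents that add atoms: none
Why: Standard borohydride reduction of an aryl aldehyde; ketal and methyl ether are inert.

Step 5
Reactants: 9 (7-methoxy-2,2-diphenyl-1,3-benzodioxol-5-yl)methanol
Product: 10 (7-methoxy-2,2-diphenyl-1,3-benzodioxol-5-yl)methyl 2,2,2-trichloroacetimidate
Conditions: Cl3CCN, DBU (10 mol %), CH2Cl2, 0 °C
Reagents that add atoms: trichloroacetonitrile, N#CC(Cl)(Cl)Cl
Why: Base-catalysed addition of the alkoxide to the nitrile (trichloroacetimidate formation), the usual activation of electron-rich benzyl alcohols for transfer under mild acid.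

Step 6
Reactants: 6 (3S)-1-[4-(benzyloxy)phenyl]hex-5-yn-3-ol; 10 (7-methoxy-2,2-diphenyl-1,3-benzodioxol-5-yl)methyl 2,2,2-trichloroacetimidate
Product: 11 6-[({(3S)-1-[4-(benzyloxy)phenyl]hex-5-yn-3-yl}oxy)methyl]-4-methoxy-2,2-diphenyl-1,3-benzodioxole
Conditions: La(OTf)3 (5 mol %), toluene, rt
Reagents that add atoms: none
Why: Lewis-acid-catalysed benzylation with a trichloroacetimidate (transfer of the stabilised benzyl cation to the alcohol oxygen); the C–O bond of the stereocentre is not broken, so the configuration is retained, and the mild lanthanide triflate should spare ketal and alkyne.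

Step 7
Reactants: 11 6-[({(3S)-1-[4-(benzyloxy)phenyl]hex-5-yn-3-yl}oxy)methyl]-4-methoxy-2,2-diphenyl-1,3-benzodioxole
Product: 12 (4S)-6-[4-(benzyloxy)phenyl]-4-[(7-methoxy-2,2-diphenyl-1,3-benzodioxol-5-yl)methoxy]hex-1-en-2-yl acetate
Conditions: [RuCl2(p-cymene)]2 (2 mol %), tri(2-furyl)phosphine (4 mol %), Na2CO3 (cat.), AcOH (2 equiv), toluene, 80 °C
Reagents that add atoms: acetic acid, CC(=O)O
Why: Ruthenium-catalysed Markovnikov hydroacyloxylation of a terminal alkyne should give the 2-acetoxy-1-alkene; the ethers, the ketal and the stereocentre are not involved under these buffered conditions.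

Step 8
Reactants: 12 (4S)-6-[4-(benzyloxy)phenyl]-4-[(7-methoxy-2,2-diphenyl-1,3-benzodioxol-5-yl)methoxy]hex-1-en-2-yl acetate
Product: 14 (2S,6S)-6-{2-[4-(benzyloxy)phenyl]ethyl}-2-(7-methoxy-2,2-diphenyl-1,3-benzodioxol-5-yl)oxan-4-one, via (E)-benzylic oxocarbenium ion 13 (not isolated)
Conditions: DDQ (2 equiv), 2,6-dichloropyridine (4 equiv), LiClO4 (cat.), 4 Å MS, ClCH2CH2Cl, rt
Reagents that add atoms: none
Why: DDQ takes an electron from the trioxygenated arene and then a hydrogen atom from the ArCH2–O carbon (net hydride abstraction) to give the aryl-conjugated (E)-oxocarbenium ion 13 paired with DDQH−; the tethered enol acetate attacks the cationic carbon through its terminal CH2, and loss of the acetyl group from the resulting acyloxocarbenium ion (to DDQH− or on work-up) unveils the C4 ketone. The closest known reaction type is the DDQ-mediated oxidative C–H cleavage of benzylic ethers with intramolecular capture by an enol acetate, an oxidatively triggered Prins/Mukaiyama-type cyclisation to 2,6-cis-oxan-4-ones. The one ring is closed by forming C2–C3 in a 6-endo-trig mode with respect to both the C=O+ bond and the enol C=C bond, through a chair. The new stereocentre C2 is controlled by C6: the oxocarbenium ion is E to avoid allylic-type strain, the arylethyl chain on C6 sits equatorial in the chair, and the aryl group is thereby also equatorial, which should give the 2,6-cis relationship, i.e. (2S) from (6S). C6 itself is never part of a cation or an enol, so it cannot erode. The step needs site selectivity among the benzylic positions; this is secured by the low oxidation potential of the trioxygenated ring and by oxygen stabilisation of the cation, whereas the 4-benzyloxyphenyl ring has one donor only, its ring CH2 has no α-oxygen, and the CPh2 ketal has no C–H at all. It also needs the cation to cyclise faster than it is hydrolysed or deprotonated, which molecular sieves, the hindered weak base and the high nucleophilicity of the enol acetate should secure. Further oxidation of 14 at C2–H is expected to be slow, since the β-carbonyl group destabilises the corresponding cation inductively.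

Step 9
Reactants: 14 (2S,6S)-6-{2-[4-(benzyloxy)phenyl]ethyl}-2-(7-methoxy-2,2-diphenyl-1,3-benzodioxol-5-yl)oxan-4-one
Product: 15 (2S,4R,6S)-6-{2-[4-(benzyloxy)phenyl]ethyl}-2-(7-methoxy-2,2-diphenyl-1,3-benzodioxol-5-yl)oxan-4-ol
Conditions: NaBH4, MeOH, −40 to 0 °C
Reagents that add atoms: none
Why: A small hydride should attack the chair ketone, whose C2 and C6 substituents are both equatorial, from the axial direction (torsional control as in substituted cyclohexanones), which places the new C4 hydroxyl equatorial and cis to both neighbours, i.e. (4R).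

Step 10
Reactants: 15 (2S,4R,6S)-6-{2-[4-(benzyloxy)phenyl]ethyl}-2-(7-methoxy-2,2-diphenyl-1,3-benzodioxol-5-yl)oxan-4-ol
Product: 16 (2S,4R,6S)-2-(3,4-dihydroxy-5-methoxyphenyl)-6-[2-(4-hydroxyphenyl)ethyl]oxan-4-ol (CNP0186008.1)
Conditions: H2 (1 atm), Pd(OH)2/C, EtOAc/MeOH, rt
Reagents that add atoms: none
Why: Hydrogenolysis of the aryl benzyl ether and of the doubly benzylic diphenylmethylene ketal under neutral conditions; no stereocentre takes part, and the ring C2–O1 bond, a benzylic dialkyl-type ether, is expected to be cleaved much more slowly at 1 atm and room temperature.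

## Compound list

1 | 1-(benzyloxy)-4-(chloromethyl)benzene | ClCc1ccc(OCc2ccccc2)cc1 | starting material
2 | (S)-epichlorohydrin, (2S)-2-(chloromethyl)oxirane | ClC[C@@H]1CO1 | starting material
3 | [4-(benzyloxy)benzyl]magnesium chloride | Cl[Mg]Cc1ccc(OCc2ccccc2)cc1 | intermediate (not isolated)
4 | (2S)-4-[4-(benzyloxy)phenyl]-1-chlorobutan-2-ol | ClC[C@@H](O)CCc1ccc(OCc2ccccc2)cc1 | intermediate
5 | (2S)-2-{2-[4-(benzyloxy)phenyl]ethyl}oxirane | C(C[C@H]1CO1)c1ccc(OCc2ccccc2)cc1 | intermediate (not isolated)
6 | (3S)-1-[4-(benzyloxy)phenyl]hex-5-yn-3-ol | C#CC[C@@H](O)CCc1ccc(OCc2ccccc2)cc1 | intermediate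
7 | 3,4-dihydroxy-5-methoxybenzaldehyde (5-hydroxyvanillin) | COc1cc(C=O)cc(O)c1O | starting material
8 | 7-methoxy-2,2-diphenyl-1,3-benzodioxole-5-carbaldehyde | COc1cc(C=O)cc2OC(c3ccccc3)(c3ccccc3)Oc12 | intermediate
9 | (7-methoxy-2,2-diphenyl-1,3-benzodioxol-5-yl)methanol | COc1cc(CO)cc2OC(c3ccccc3)(c3ccccc3)Oc12 | intermediate
10 | (7-methoxy-2,2-diphenyl-1,3-benzodioxol-5-yl)methyl 2,2,2-trichloroacetimidate | COc1cc(COC(=N)C(Cl)(Cl)Cl)cc2OC(c3ccccc3)(c3ccccc3)Oc12 | intermediate
11 | 6-[({(3S)-1-[4-(benzyloxy)phenyl]hex-5-yn-3-yl}oxy)methyl]-4-methoxy-2,2-diphenyl-1,3-benzodioxole | COc1cc(CO[C@H](CC#C)CCc3ccc(OCc4ccccc4)cc3)cc2OC(c3ccccc3)(c3ccccc3)Oc12 | intermediate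
12 | (4S)-6-[4-(benzyloxy)phenyl]-4-[(7-methoxy-2,2-diphenyl-1,3-benzodioxol-5-yl)methoxy]hex-1-en-2-yl acetate | COc1cc(CO[C@H](CC(=C)OC(C)=O)CCc3ccc(OCc4ccccc4)cc3)cc2OC(c3ccccc3)(c3ccccc3)Oc12 | intermediate
13 | (E)-benzylic oxocarbenium ion from 12 (cation; counter-ion DDQH−), (S) at the ether carbon | COc1cc(/C=[O+]/[C@H](CC(=C)OC(C)=O)CCc3ccc(OCc4ccccc4)cc3)cc2OC(c3ccccc3)(c3ccccc3)Oc12 | intermediate (not isolated)
14 | (2S,6S)-6-{2-[4-(benzyloxy)phenyl]ethyl}-2-(7-methoxy-2,2-diphenyl-1,3-benzodioxol-5-yl)oxan-4-one | COc1cc([C@@H]2CC(=O)C[C@H](CCc3ccc(OCc4ccccc4)cc3)O2)cc2OC(c3ccccc3)(c3ccccc3)Oc12 | intermediate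
15 | (2S,4R,6S)-6-{2-[4-(benzyloxy)phenyl]ethyl}-2-(7-methoxy-2,2-diphenyl-1,3-benzodioxol-5-yl)oxan-4-ol | COc1cc([C@@H]2C[C@H](O)C[C@H](CCc3ccc(OCc4ccccc4)cc3)O2)cc2OC(c3ccccc3)(c3ccccc3)Oc12 | intermediate
16 | (2S,4R,6S)-2-(3,4-dihydroxy-5-methoxyphenyl)-6-[2-(4-hydroxyphenyl)ethyl]oxan-4-ol | COc1cc([C@@H]2C[C@H](O)C[C@H](CCc3ccc(O)cc3)O2)cc(O)c1O | target

## Step count and least certain steps

Total step count: 10. Longest linear sequence: 8 steps (7 to 16 through steps 3–10); the other branch (1 and 2 to 16 through steps 1, 2, 6–10) has 7.

**Step 8 (key step).** The most likely failure is that the oxocarbenium ion is lost before it cyclises, by hydrolysis with adventitious water back to aldehyde and alcohol. Hydride abstraction could also be slow, because the ring oxygen para to the reacting carbon is flanked by two ortho substituents. Slow oxidation of the electron-rich product is a further risk. The fallback avoids the C–H oxidation and sets out from 6 and 8. Double deprotonation of 6 (n-BuLi, THF, −78 °C) and addition to 8 would give the propargylic diol (5S)-7-[4-(benzyloxy)phenyl]-1-(7-methoxy-2,2-diphenyl-1,3-benzodioxol-5-yl)hept-2-yne-1,5-diol F1 as a mixture of C1 epimers, which is of no consequence. A Meyer–Schuster rearrangement (Ph3PAuNTf2 cat., MeOH/toluene, rt) would move the oxygen and give the hydroxy enone (1E,5S)-7-[4-(benzyloxy)phenyl]-5-hydroxy-1-(7-methoxy-2,2-diphenyl-1,3-benzodioxol-5-yl)hept-1-en-3-one F2. An equilibrating intramolecular oxa-Michael addition (DBU or Amberlyst-15, CH2Cl2) should then close the ring to the thermodynamic 2,6-cis ketone, which returns to the route at 14.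

**Step 7.** The likely failures are catalyst inhibition by the Lewis-basic ethers, incomplete regiocontrol of the acetic acid addition, and acid-promoted loss of the electron-rich benzyl ether at 80 °C. The fallback sets out from 11 and replaces hydroacyloxylation by hydration and enolate O-acylation. Gold-catalysed Markovnikov hydration (Ph3PAuNTf2 cat., dioxane/H2O) would give the methyl ketone (4S)-6-[4-(benzyloxy)phenyl]-4-[(7-methoxy-2,2-diphenyl-1,3-benzodioxol-5-yl)methoxy]hexan-2-one F3. Kinetic deprotonation at the methyl group (LDA, THF, −78 °C) and trapping with acetic anhydride should give the less substituted enol acetate, which returns to the route at 12.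

**Step 6.** The likely failure is ionisation of the very electron-rich imidate faster than its capture by the hindered secondary alcohol, which leads to self-alkylation of the arene and imidate-to-amide rearrangement. The fallback sets out from 9 and switches from cation transfer to an SN2 Williamson etherification. PBr3 (Et2O, 0 °C) would give 6-(bromomethyl)-4-methoxy-2,2-diphenyl-1,3-benzodioxole F4, and the sodium alkoxide of 6 (NaH, Bu4NI cat., THF/DMF, 0 °C to rt) would be alkylated with it, which returns to the route at 11.

**Step 10.** The likely failure is over-reduction: hydrogenolytic opening of the benzylic C2–O1 bond once the para-hydroxyl is free, or, if the catalyst is tamed to prevent this, stalled cleavage of the ketal. The fallback sets out from 15 and avoids hydrogen. Aqueous acetic acid (AcOH/H2O 4:1, 70 °C) would hydrolyse the ketal to 5-[(2S,4R,6S)-6-{2-[4-(benzyloxy)phenyl]ethyl}-4-hydroxyoxan-2-yl]-3-methoxybenzene-1,2-diol F5. Any reversible ionisation at C2 under these conditions should return the all-equatorial isomer. The remaining aryl benzyl ether would then be cleaved with BCl3 and pentamethylbenzene as cation scavenger (CH2Cl2, −78 °C), which returns to the route at 16.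

## Further compounds

F1 | step 8 | (5S)-7-[4-(benzyloxy)phenyl]-1-(7-methoxy-2,2-diphenyl-1,3-benzodioxol-5-yl)hept-2-yne-1,5-diol (both C1 epimers) | COc1cc(C(O)C#CC[C@@H](O)CCc3ccc(OCc4ccccc4)cc3)cc2OC(c3ccccc3)(c3ccccc3)Oc12
F2 | step 8 | (1E,5S)-7-[4-(benzyloxy)phenyl]-5-hydroxy-1-(7-methoxy-2,2-diphenyl-1,3-benzodioxol-5-yl)hept-1-en-3-one | COc1cc(/C=C/C(=O)C[C@@H](O)CCc3ccc(OCc4ccccc4)cc3)cc2OC(c3ccccc3)(c3ccccc3)Oc12
F3 | step 7 | (4S)-6-[4-(benzyloxy)phenyl]-4-[(7-methoxy-2,2-diphenyl-1,3-benzodioxol-5-yl)methoxy]hexan-2-one | COc1cc(CO[C@H](CC(C)=O)CCc3ccc(OCc4ccccc4)cc3)cc2OC(c3ccccc3)(c3ccccc3)Oc12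
F4 | step 6 | 6-(bromomethyl)-4-methoxy-2,2-diphenyl-1,3-benzodioxole | COc1cc(CBr)cc2OC(c3ccccc3)(c3ccccc3)Oc12
F5 | step 10 | 5-[(2S,4R,6S)-6-{2-[4-(benzyloxy)phenyl]ethyl}-4-hydroxyoxan-2-yl]-3-methoxybenzene-1,2-diol | COc1cc([C@@H]2C[C@H](O)C[C@H](CCc3ccc(OCc4ccccc4)cc3)O2)cc(O)c1O
A1 | alternative 1 | (3S)-1-[4-(benzyloxy)phenyl]hex-5-en-3-ol | C=CC[C@@H](O)CCc1ccc(OCc2ccccc2)cc1
A2 | alternative 1 | (2S,4R,6S)-6-{2-[4-(benzyloxy)phenyl]ethyl}-2-(7-methoxy-2,2-diphenyl-1,3-benzodioxol-5-yl)oxan-4-yl trifluoroacetate | COc1cc([C@@H]2C[C@H](OC(=O)C(F)(F)F)C[C@H](CCc3ccc(OCc4ccccc4)cc3)O2)cc2OC(c3ccccc3)(c3ccccc3)Oc12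
A3 | alternative 2 | triethyl{[(3E)-4-(7-methoxy-2,2-diphenyl-1,3-benzodioxol-5-yl)buta-1,3-dien-2-yl]oxy}silane | COc1cc(/C=C/C(=C)O[Si](CC)(CC)CC)cc2OC(c3ccccc3)(c3ccccc3)Oc12
A4 | alternative 2 | 3-[4-(benzyloxy)phenyl]propanal | O=CCCc1ccc(OCc2ccccc2)cc1
A5 | alternative 2 | {[(2S,6S)-2-{2-[4-(benzyloxy)phenyl]ethyl}-6-(7-methoxy-2,2-diphenyl-1,3-benzodioxol-5-yl)-3,6-dihydro-2H-pyran-4-yl]oxy}triethylsilane | COc1cc([C@@H]2C=C(O[Si](CC)(CC)CC)C[C@H](CCc3ccc(OCc4ccccc4)cc3)O2)cc2OC(c3ccccc3)(c3ccccc3)Oc12
A6 | alternative 3 | (4R,6S)-6-{2-[4-(benzyloxy)phenyl]ethyl}-4-[(tert-butyldimethylsilyl)oxy]oxan-2-one | O=C1C[C@H](O[Si](C)(C)C(C)(C)C)C[C@H](CCc2ccc(OCc3ccccc3)cc2)O1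
A7 | alternative 3 | 6-bromo-4-methoxy-2,2-diphenyl-1,3-benzodioxole | COc1cc(Br)cc2OC(c3ccccc3)(c3ccccc3)Oc12
A8 | alternative 3 | (2S,4R,6S)-6-{2-[4-(benzyloxy)phenyl]ethyl}-4-[(tert-butyldimethylsilyl)oxy]-2-(7-methoxy-2,2-diphenyl-1,3-benzodioxol-5-yl)oxan-2-ol (anomer drawn with the aryl group equatorial) | COc1cc([C@]2(O)C[C@H](O[Si](C)(C)C(C)(C)C)C[C@H](CCc3ccc(OCc4ccccc4)cc3)O2)cc2OC(c3ccccc3)(c3ccccc3)Oc12
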